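C1' is the CH2 between the two rings, C2' the cyclopentane CH that carries it, C3' the C(CH3)(OH) carbon, C4' and C5' the ring CH2 groups, and C6' the CH bearing the isopropenyl group.
Retrosynthetic cuts, in order: C3'–CH3 (methyl addition to a cyclopentanone); C1'–C4 of the cyclohexadienone (Michael addition of a gem-diprenyl acylphloroglucinol trione to an exo-methylene ketone); C2'–C1' and C6'–isopropenyl together (back to cyclopent-2-enone); the two prenyl–C6 bonds and the ring–acyl bond of the trione (back to phloroglucinol).
Enabling feature: C6', C2' and C3' are three neighbouring atoms of the cyclopentane ring, C6' and C2' being trans-substituted CH groups and C3' a tertiary carbinol; they are the β-carbon, the α-carbon and the carbonyl carbon of cyclopent-2-enone and can take a nucleophile, an electrophile and a second nucleophile in turn.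
Forward: no ring is built; the five-membered ring enters as cyclopentenone and the six-membered ring as phloroglucinol. Isopropenyl and C1' are attached in one flask, the resulting Mannich base is quaternised, the trione is made in two steps, the fragments are joined at C1', and the methyl group is added last.
Stereochemistry: C6' comes from the chiral copper catalyst; C2' is set trans to C6' by anti approach of the iminium ion and again by equilibration after the Michael step; C3' is set by methyl attack anti to C1'.

Key step: step 1

Assumption: the enolised β-triketones 11, 13 and 14 are drawn as the tautomer of the target SMILES, and the antipode of the ferrocenyl diphosphine in step 1 is the one that gives the 3R centre, to be identified once on protonated enolate 4, because the sense of induction for an alkenyl Grignard reagent is not secure.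

Step 1
Reactants: 1 cyclopent-2-en-1-one; 2 isopropenylmagnesium bromide; 3 N,N-dimethylmethaniminium iodide (Eschenmoser's salt)
Product: 5 (2R,3R)-2-[(dimethylamino)methyl]-3-(prop-1-en-2-yl)cyclopentan-1-one, via bromomagnesium (3R)-3-(prop-1-en-2-yl)cyclopent-1-en-1-olate 4 (not isolated)
Conditions: CuBr·SMe2 (5 mol %), Josiphos-type ligand 1-[2-(diphenylphosphino)ferrocenyl]ethyldicyclohexylphosphine (C36H44FeP2, one antipode, 6 mol %), t-BuOMe, −78 °C, 2 (1.2 equiv) added over 2 h; then 3 (1.5 equiv), CH2Cl2, −78 → 0 °C; aq NaHCO3, acid–base extraction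
Reagents that add atoms: isopropenylmagnesium bromide 2, C=C(C)[Mg]Br; N,N-dimethylmethaniminium iodide 3, C=[N+](C)C.[I-]
Why: A chiral bisphosphine complex of monovalent copper takes the isopropenyl group from 2, binds the enone as a π-complex, adds oxidatively at the β-carbon to a trivalent copper intermediate and releases the C1–C2 magnesium enolate 4 by reductive elimination, and 4 then attacks the iminium carbon of 3 in a Mannich reaction. The closest known reaction type is the copper-catalysed asymmetric conjugate addition of Grignard reagents to cyclic enones with trapping of the magnesium enolate by iminium or other onium electrophiles, a one-flask relative of the cuprate addition/Eschenmoser-salt sequence. No ring is closed. C3 is set by the ligand, which shields one face of the copper-bound enone, and C2 is set by the substrate, because the iminium ion approaches the enolate anti to the new isopropenyl group and the trans ketone is also the more stable epimer. The step needs 1,4- over 1,2-addition, which copper catalysis, slow addition of 2 and −78 °C should secure, and reaction at C2 only, which follows from the regiospecific formation of 4 and its trapping before any proton exchange. The basic nitrogen of 5 allows purification by extraction and, if needed, enrichment by crystallisation of a salt.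

Step 2
Reactants: 5 (2R,3R)-2-[(dimethylamino)methyl]-3-(prop-1-en-2-yl)cyclopentan-1-one
Product: 6 N,N,N-trimethyl-1-[(1R,5R)-2-oxo-5-(prop-1-en-2-yl)cyclopentyl]methanaminium iodide
Conditions: MeI (3 equiv), Et2O, 0 °C → rt, dark; filtration
Reagents that add atoms: iodomethane, CI
Why: Menshutkin quaternisation of the tertiary amine by SN2 attack on iodomethane should precipitate the salt from ether, and since no base is present neither stereocentre is touched.

Step 3
Reactants: 7 benzene-1,3,5-triol (phloroglucinol); 8 2-methylpropanoyl chloride
Product: 9 2-methyl-1-(2,4,6-trihydroxyphenyl)propan-1-one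
Conditions: AlCl3 (3.5 equiv), PhNO2/CH2Cl2, 0 → 40 °C; ice, aq HCl
Reagents that add atoms: 2-methylpropanoyl chloride 8, CC(C)C(=O)Cl
Why: Friedel–Crafts C-acylation of the electron-rich triphenol should stop after one acyl group because the hydrogen-bonded aryl ketone deactivates the ring; no stereocentre is formed.

Step 4
Reactants: 9 2-methyl-1-(2,4,6-trihydroxyphenyl)propan-1-one; 10 1-bromo-3-methylbut-2-ene (prenyl bromide)
Product: 11 3,5-dihydroxy-6,6-bis(3-methylbut-2-en-1-yl)-2-(2-methylpropanoyl)cyclohexa-2,4-dien-1-one
Conditions: NaOMe (3 equiv), 10 (2.1 equiv), MeOH, 0 °C → rt; aq HCl to pH 3, chromatography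
Reagents that add atoms: 1-bromo-3-methylbut-2-ene 10, CC(C)=CCBr
Why: In this base-mediated dearomative C-alkylation of an acylphloroglucinol the phenolate is alkylated at carbon in methanol, and the second prenyl group should enter at the already prenylated carbon because that gives a β-triketone whose stabilised enolate resists a third alkylation when only two equivalents of bromide are offered; the new quaternary carbon bears two identical groups and is not a stereocentre.

Step 5
Reactants: 6 N,N,N-trimethyl-1-[(1R,5R)-2-oxo-5-(prop-1-en-2-yl)cyclopentyl]methanaminium iodide; 11 3,5-dihydroxy-6,6-bis(3-methylbut-2-en-1-yl)-2-(2-methylpropanoyl)cyclohexa-2,4-dien-1-one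
Product: 13 3,5-dihydroxy-6,6-bis(3-methylbut-2-en-1-yl)-2-(2-methylpropanoyl)-4-{[(1S,5R)-2-oxo-5-(prop-1-en-2-yl)cyclopentyl]methyl}cyclohexa-2,4-dien-1-one, via (3S)-2-methylidene-3-(prop-1-en-2-yl)cyclopentan-1-one 12 (not isolated)
Conditions: K2CO3 (2.5 equiv), MeCN, 0 °C → rt, 12 h; citrate buffer pH 4
Reagents that add atoms: none
Why: Carbonate turns 11 into its enolate and induces E1cB loss of trimethylamine from 6, and the exo-methylene ketone 12 is intercepted as it forms by Michael addition of the trione enolate through its only hydrogen-bearing ring carbon (the classical use of a Mannich base methiodide as a latent vinyl ketone), which leaves 12 little time to isomerise at its doubly allylic carbon; the cyclopentanone α-carbon is re-formed by protonation and should equilibrate under the basic conditions to the more stable trans relationship with the isopropenyl group.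

Step 6
Reactants: 13 3,5-dihydroxy-6,6-bis(3-methylbut-2-en-1-yl)-2-(2-methylpropanoyl)-4-{[(1S,5R)-2-oxo-5-(prop-1-en-2-yl)cyclopentyl]methyl}cyclohexa-2,4-dien-1-one
Product: 14 3,5-dihydroxy-4-{[(1S,2R,5R)-2-hydroxy-2-methyl-5-(prop-1-en-2-yl)cyclopentyl]methyl}-6,6-bis(3-methylbut-2-en-1-yl)-2-(2-methylpropanoyl)cyclohexa-2,4-dien-1-one (target, CNP0290578.2)
Conditions: MeLi (5 equiv), CeCl3 (5.5 equiv, dried), THF, −78 °C, 1 h; then 13, −78 → −40 °C; sat. aq NH4Cl
Reagents that add atoms: methyllithium, C[Li] (used as dichloro(methyl)cerium, C[Ce](Cl)Cl, formed in the flask from CeCl3)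
Why: In this Imamoto organocerium 1,2-addition two equivalents of the reagent convert the acidic enols into a dienolate whose ring carbonyls and acyl group are no longer electrophilic, and the weakly basic methylcerium should then add to the cyclopentanone without enolising it, from the face anti to the C1' substituent on the neighbouring carbon as is usual for 2-substituted cyclopentanones, which places the hydroxyl cis to C1' and gives the R carbinol.

Compound list
1 | cyclopent-2-en-1-one | O=C1C=CCC1 | starting material
2 | isopropenylmagnesium bromide [bromo(prop-1-en-2-yl)magnesium] | C=C(C)[Mg]Br | starting material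
3 | N,N-dimethylmethaniminium iodide (Eschenmoser's salt) | C=[N+](C)C.[I-] | starting material
4 | bromomagnesium (3R)-3-(prop-1-en-2-yl)cyclopent-1-en-1-olate | C=C(C)[C@@H]1CCC(O[Mg]Br)=C1 | intermediate (not isolated)
5 | (2R,3R)-2-[(dimethylamino)methyl]-3-(prop-1-en-2-yl)cyclopentan-1-one | C=C(C)[C@@H]1CCC(=O)[C@H]1CN(C)C | intermediate
6 | N,N,N-trimethyl-1-[(1R,5R)-2-oxo-5-(prop-1-en-2-yl)cyclopentyl]methanaminium iodide | C=C(C)[C@@H]1CCC(=O)[C@H]1C[N+](C)(C)C.[I-] | intermediate
7 | benzene-1,3,5-triol (phloroglucinol) | Oc1cc(O)cc(O)c1 | starting material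
8 | 2-methylpropanoyl chloride | CC(C)C(=O)Cl | starting material
9 | 2-methyl-1-(2,4,6-trihydroxyphenyl)propan-1-one | CC(C)C(=O)c1c(O)cc(O)cc1O | intermediate
10 | 1-bromo-3-methylbut-2-ene (prenyl bromide) | CC(C)=CCBr | starting material
11 | 3,5-dihydroxy-6,6-bis(3-methylbut-2-en-1-yl)-2-(2-methylpropanoyl)cyclohexa-2,4-dien-1-one | CC(C)C(=O)C1=C(O)C=C(O)C(CC=C(C)C)(CC=C(C)C)C1=O | intermediate
12 | (3S)-2-methylidene-3-(prop-1-en-2-yl)cyclopentan-1-one | C=C(C)[C@@H]1CCC(=O)C1=C | intermediate (not isolated)
13 | 3,5-dihydroxy-6,6-bis(3-methylbut-2-en-1-yl)-2-(2-methylpropanoyl)-4-{[(1S,5R)-2-oxo-5-(prop-1-en-2-yl)cyclopentyl]methyl}cyclohexa-2,4-dien-1-one | C=C(C)[C@@H]1CCC(=O)[C@H]1CC1=C(O)C(CC=C(C)C)(CC=C(C)C)C(=O)C(C(=O)C(C)C)=C1O | intermediate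
14 | 3,5-dihydroxy-4-{[(1S,2R,5R)-2-hydroxy-2-methyl-5-(prop-1-en-2-yl)cyclopentyl]methyl}-6,6-bis(3-methylbut-2-en-1-yl)-2-(2-methylpropanoyl)cyclohexa-2,4-dien-1-one | C=C(C)[C@@H]1CC[C@@](C)(O)[C@H]1CC1=C(O)C(CC=C(C)C)(CC=C(C)C)C(=O)C(C(=O)C(C)C)=C1O | target

Total step count: 6. Longest linear sequence: 4 steps (1 → 2 → 5 → 6; the branch 3 → 4 → 5 → 6 is equally long).

Steps most likely to fail

First, step 1. The copper catalyst may discriminate poorly between the enone faces when it transfers an sp2 group to the small, flat cyclopentenone, so that 5 would form with low enantiomeric excess, possibly with some 1,2-addition. The fallback sets out again from 1, 2 and 3 and replaces asymmetric catalysis by a classical resolution. The same conjugate addition–Mannich sequence with CuBr·SMe2 alone (THF, −78 °C) should give rac-trans-2-[(dimethylamino)methyl]-3-(prop-1-en-2-yl)cyclopentan-1-one F1. Crystallisation with one antipode of O,O'-dibenzoyltartaric acid (whichever one pairs with the wanted amine) should give (2R,3R)-2-[(dimethylamino)methyl]-3-(prop-1-en-2-yl)cyclopentan-1-one hydrogen 2,3-bis(benzoyloxy)butanedioate F2. Aqueous NaHCO3 then liberates 5, where the route is rejoined.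

Second, step 6. The two enol protons consume the reagent and may give cerium enolates that aggregate or precipitate in THF, so that addition to the ketone (which may also rest as a cyclic hemiketal with the neighbouring enol) stays incomplete or gives way to enolisation. The fallback sets out from 13 and replaces the one-step C-methylation by a methylene transfer followed by a reduction. Dimethylsulfonium methylide (Me3SI, NaH, DMSO/THF, 0 °C → rt, excess) should convert the soluble disodium enolate of 13 in a Corey–Chaykovsky epoxidation into 3,5-dihydroxy-6,6-bis(3-methylbut-2-en-1-yl)-2-(2-methylpropanoyl)-4-{[(3R,4S,5R)-5-(prop-1-en-2-yl)-1-oxaspiro[2.4]heptan-4-yl]methyl}cyclohexa-2,4-dien-1-one F3, the ylide carbon entering anti to C1' just as methyl would. LiEt3BH (excess, THF, 0 °C, the trione being shielded as its enolate) should then open the oxirane at its CH2 carbon and give 14 directly.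

Third, step 4. The second alkylation may show poor site selectivity (attack at the other free ring carbon, a third prenylation or O-alkylation), leaving little 11. The fallback blocks the carbon that must stay free; it sets out from 8 and 10 and takes commercial methyl 2,4,6-trihydroxybenzoate F4 in place of 7. Friedel–Crafts acylation with 8 (AlCl3, PhNO2) should give methyl 2,4,6-trihydroxy-3-(2-methylpropanoyl)benzoate F5, which has only one unsubstituted ring carbon. NaOMe and 10 in MeOH should then place both prenyl groups there to give methyl 2,6-dihydroxy-3,3-bis(3-methylbut-2-en-1-yl)-5-(2-methylpropanoyl)-4-oxocyclohexa-1,5-diene-1-carboxylate F6. Saponification (LiOH, aq THF, 40 °C) and acidification to pH 3 should let the vinylogous β-keto acid lose CO2 and deliver 11, where the route continues with step 5.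

Further compounds
F1 | step 1 | rac-trans-2-[(dimethylamino)methyl]-3-(prop-1-en-2-yl)cyclopentan-1-one (1:1 mixture of 5 and its mirror image) | C=C(C)[C@@H]1CCC(=O)[C@H]1CN(C)C.C=C(C)[C@H]1CCC(=O)[C@@H]1CN(C)C
F2 | step 1 | (2R,3R)-2-[(dimethylamino)methyl]-3-(prop-1-en-2-yl)cyclopentan-1-one hydrogen 2,3-bis(benzoyloxy)butanedioate (one antipode of the acid, whose configuration the SMILES omits) | C=C(C)[C@@H]1CCC(=O)[C@H]1C[NH+](C)C.OC(=O)C(OC(=O)c1ccccc1)C(OC(=O)c1ccccc1)C([O-])=O
F3 | step 6 | 3,5-dihydroxy-6,6-bis(3-methylbut-2-en-1-yl)-2-(2-methylpropanoyl)-4-{[(3R,4S,5R)-5-(prop-1-en-2-yl)-1-oxaspiro[2.4]heptan-4-yl]methyl}cyclohexa-2,4-dien-1-one | C=C(C)[C@@H]1CC[C@]2(CO2)[C@H]1CC1=C(O)C(CC=C(C)C)(CC=C(C)C)C(=O)C(C(=O)C(C)C)=C1O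
F4 | step 4 | methyl 2,4,6-trihydroxybenzoate (bought) | COC(=O)c1c(O)cc(O)cc1O
F5 | step 4 | methyl 2,4,6-trihydroxy-3-(2-methylpropanoyl)benzoate | COC(=O)c1c(O)cc(O)c(C(=O)C(C)C)c1O
F6 | step 4 | methyl 2,6-dihydroxy-3,3-bis(3-methylbut-2-en-1-yl)-5-(2-methylpropanoyl)-4-oxocyclohexa-1,5-diene-1-carboxylate | COC(=O)C1=C(O)C(CC=C(C)C)(CC=C(C)C)C(=O)C(C(=O)C(C)C)=C1O
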